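**Retrosynthetic overview**

1. The side chain is numbered C1'–C16' from the benzylic carbon. The arene is bought; the only ring to build is the oxolane O/C12'/C13'/C14'/C15'.
2. Late disconnections: the O5' acetate; C1'–C2' together with the C3' methyl (methylalumination of a terminal alkyne, Pd coupling with a benzylic chloride); C4'–C5' (asymmetric propargylation of a C5' enal from a geraniol-derived C5'–C12' unit).
3. Key disconnection: C12'–C13' and O–C12' in one operation. The oxolane is grown from the oxirane O/C14'/C15' of (R)-3,3-dimethylglycidol by inserting C13' and C12' between the oxirane oxygen and C14' (3 → 5 ring expansion); the partner is the C12' allylic sulfone of the geranyl unit.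
4. Enabling feature: the 2,3-epoxy-1-ol triad C13'(OH)–C14'–C15'(O) with a fully substituted C15', so that Payne transposition moves the electrophilic site to C13' and leaves the oxirane oxygen on C15'; and C12', which is both α-sulfonyl and allylic (carbanion first, π-allyl electrophile second).
5. Ring order: oxirane (step 1) → transposed oxirane (in the flask) → oxolane (step 6); the sulfonyl group leaves in the same step.

Key step: step 6

Assumption: the sense of induction of the chiral catalysts (bisphosphine in step 6, phosphoric acid in step 10) is taken from the usual working models; if a test run shows the opposite sense, the antipodal catalyst is used and nothing else changes.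

**Route**

Step 1
Reactants: 1 3-methylbut-2-en-1-ol (prenol)
Product: 2 [(2R)-3,3-dimethyloxiran-2-yl]methanol
Conditions: Ti(OiPr)4 (cat.), D-(−)-diisopropyl tartrate (cat.), t-BuOOH, 4 Å MS, CH2Cl2, −20 °C
Reagents that add atoms: tert-butyl hydroperoxide, CC(C)(C)OO
Why: Katsuki–Sharpless asymmetric epoxidation of an allylic alcohol; with the D-(−)-tartrate the oxygen should be delivered to the face that makes the oxirane CH carbon R, the centre that becomes C14' after one inversion.

Step 2
Reactants: 3 geraniol [(2E)-3,7-dimethylocta-2,6-dien-1-ol]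
Product: 4 1-({[(2E)-3,7-dimethylocta-2,6-dien-1-yl]oxy}methyl)-4-methoxybenzene (geranyl PMB ether)
Conditions: NaH, Bu4NI (cat.), THF, 0 → 23 °C
Reagents that add atoms: 4-methoxybenzyl chloride, COc1ccc(CCl)cc1
Why: Williamson etherification of the primary allylic alkoxide; the PMB ether tolerates the basic key step and is removed oxidatively later.

Step 3
Reactants: 4 geranyl PMB ether
Product: 5 (2E,6E)-8-[(4-methoxybenzyl)oxy]-2,6-dimethylocta-2,6-dien-1-ol
Conditions: SeO2 (cat.), t-BuOOH, salicylic acid (cat.), CH2Cl2, 0 → 23 °C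
Reagents that add atoms: tert-butyl hydroperoxide, CC(C)(C)OO
Why: SeO2/t-BuOOH allylic oxidation (ene reaction, then [2,3]-shift) should attack the E-methyl group of the terminal isopropylidene unit, the most electron-rich alkene, and give the (E)-allylic alcohol whose carbinol carbon becomes C12'.

Step 4
Reactants: 5 (2E,6E)-8-[(4-methoxybenzyl)oxy]-2,6-dimethylocta-2,6-dien-1-ol
Product: 6 1-({[(2E,6E)-8-bromo-3,7-dimethylocta-2,6-dien-1-yl]oxy}methyl)-4-methoxybenzene
Conditions: CBr4, PPh3, CH2Cl2, 0 °C
Reagents that add atoms: carbon tetrabromide, BrC(Br)(Br)Br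
Why: Appel bromination of a primary allylic alcohol under neutral conditions, without allylic transposition.

Step 5
Reactants: 6 allylic bromide
Product: 7 1-methoxy-4-({[(2E,6E)-3,7-dimethyl-8-(phenylsulfonyl)octa-2,6-dien-1-yl]oxy}methyl)benzene (allyl sulfone)
Conditions: PhSO2Na, DMF, 23 °C
Reagents that add atoms: sodium benzenesulfinate, [Na+].[O-]S(=O)c1ccccc1
Why: SN2 S-alkylation of the sulfinate by the primary allylic bromide gives the allyl sulfone, which makes C12' acidic and, later, ionisable.

Step 6
Reactants: 7 allyl sulfone; 2 [(2R)-3,3-dimethyloxiran-2-yl]methanol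
Product: 10 (3S,5S)-5-[(2E,6E)-8-[(4-methoxybenzyl)oxy]-6-methylocta-2,6-dien-2-yl]-2,2-dimethyloxolan-3-ol, via Payne oxirane alkoxide 8 (not isolated), via C12'-sulfonyl diol 9 (not isolated)
Conditions: NaH (2.1 equiv), DMSO/THF, 23 → 55 °C; then, same flask, Pd2(dba)3·CHCl3 (2.5 mol %), (S,S)-1,2-diaminocyclohexane bis(2-diphenylphosphinobenzamide) ligand (7.5 mol %), 55 °C, dilute
Reagents that add atoms: none
Why: Proposed new method: NaH gives the alkoxide of 2 and the allyl-sulfonyl carbanion of 7; the alkoxide equilibrates by Payne rearrangement (3-exo-tet, inversion at C14') to the terminal oxirane 8, the carbanion opens 8 at its CH2 carbon through its α-carbon (C12'–C13' bond, 9), and Pd(0) then ionises the allylic C12'–S bond so that the tertiary C15' alkoxide closes the oxolane on the π-allyl terminus C12' (5-exo, anti to Pd) with loss of sulfinate, the oxygen of the original oxirane ending as the ring oxygen and the ring having grown by C13' and C12'. The closest known reaction types are the Payne rearrangement/sulfoxonium-ylide relay ring expansion of 2,3-epoxy alcohols to oxolan-3-ols, the opening of terminal epoxides by sulfonyl carbanions and the Pd-catalysed allylic substitution of allyl sulfones (Tsuji–Trost type), here merged so that one carbon acts first as nucleophile and then as electrophile. C14' (S) comes from the R centre of 2 by the single SN2 inversion of the Payne step and is not touched again. C12' (S) is set in the ring closure: the C12' epimers of 9 interconvert through the α-sulfonyl carbanion in the basic medium, ionisation and anti attack give net retention, and the chiral bisphosphine together with the pseudo-equatorial placing of the allyl unit and of O14' in the envelope transition state should select the epimer that leads to the 3,5-cis ring. The step needs attack at C13' and not at the oxirane carbons of 2 (secured by the fully substituted C15' and the neopentyl-like C14'), α- and not γ-alkylation of the allyl sulfone, five- and not four- or seven-membered ether closure (O15' on C12' against O14' on C12' or attack at C10'), and retention of the E C10'=C11' bond (the syn,syn π-allyl from the E sulfone has no low-energy route to the anti form).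

Step 7
Reactants: 10 oxolanol
Product: 11 tert-butyl{[(3S,5S)-5-[(2E,6E)-8-[(4-methoxybenzyl)oxy]-6-methylocta-2,6-dien-2-yl]-2,2-dimethyloxolan-3-yl]oxy}dimethylsilane
Conditions: TBSOTf, 2,6-lutidine, CH2Cl2, −78 → 0 °C
Reagents that add atoms: tert-butyldimethylsilyl trifluoromethanesulfonate, CC(C)(C)[Si](C)(C)OS(=O)(=O)C(F)(F)F
Why: Silylation of the hindered secondary C14' hydroxyl with the silyl triflate masks it so that only O5' can be acetylated later.

Step 8
Reactants: 11 silyl ether
Product: 12 (2E,6E)-7-[(2S,4S)-4-(tert-butyldimethylsilyloxy)-5,5-dimethyloxolan-2-yl]-3-methylocta-2,6-dien-1-ol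
Conditions: DDQ, CH2Cl2/pH 7 buffer, 0 °C
Reagents that add atoms: none
Why: Oxidative PMB cleavage by DDQ (hydride abstraction at the electron-rich benzylic position, hydrolysis of the oxocarbenium ion) should leave the silyl ether, the oxolane and the alkenes untouched.

Step 9
Reactants: 12 allylic alcohol
Product: 13 (2E,6E)-7-[(2S,4S)-4-(tert-butyldimethylsilyloxy)-5,5-dimethyloxolan-2-yl]-3-methylocta-2,6-dienal
Conditions: MnO2 (activated, excess), CH2Cl2, 23 °C
Reagents that add atoms: none
Why: Chemoselective MnO2 oxidation of the primary allylic alcohol to the (E)-enal without E/Z isomerisation.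

Step 10
Reactants: 13 enal
Product: 14 (4R,5E,9E)-10-[(2S,4S)-4-(tert-butyldimethylsilyloxy)-5,5-dimethyloxolan-2-yl]-6-methylundeca-5,9-dien-1-yn-4-ol
Conditions: allenylboronic acid pinacol ester, (R)-TRIP phosphoric acid (5 mol %), 4 Å MS, toluene, −20 °C
Reagents that add atoms: allenylboronic acid pinacol ester, C=C=CB1OC(C)(C)C(C)(C)O1
Why: Chiral phosphoric acid-catalysed propargylboration of the aldehyde with the allenyl boronate through a six-membered chair transition state (SE2'); the catalyst shields one face of the acid-bound aldehyde and should set C5' as R, the remote centres having no influence.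

Step 11
Reactants: 15 4-methoxy-2-methylphenol
Product: 16 2-hydroxy-5-methoxy-3-methylbenzaldehyde
Conditions: MgCl2, Et3N, (CH2O)n, THF, reflux
Reagents that add atoms: paraformaldehyde (formaldehyde unit), C=O
Why: Magnesium phenoxide-directed ortho-formylation (Casnati–Skattebøl type) can only occupy the single free ortho position, a second formaldehyde acting as hydride acceptor.

Step 12
Reactants: 16 salicylaldehyde
Product: 17 2-(tert-butyldimethylsilyloxy)-5-methoxy-3-methylbenzaldehyde
Conditions: TBSCl, imidazole, DMF, 40 °C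
Reagents that add atoms: tert-butyldimethylsilyl chloride, CC(C)(C)[Si](C)(C)Cl
Why: Silyl ether formation on the phenol prevents quinone-methide formation from the later benzylic chloride and should survive organoaluminium, Pd and acylation conditions.

Step 13
Reactants: 17 silylated aldehyde
Product: 18 [2-(tert-butyldimethylsilyloxy)-5-methoxy-3-methylphenyl]methanol
Conditions: NaBH4, MeOH/THF, 0 °C
Reagents that add atoms: none
Why: Hydride reduction of the aryl aldehyde to the benzylic alcohol at low temperature, where O-to-O silyl migration should be slow.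

Step 14
Reactants: 18 benzylic alcohol
Product: 19 tert-butyl[2-(chloromethyl)-4-methoxy-6-methylphenoxy]dimethylsilane
Conditions: PPh3, N-chlorosuccinimide, CH2Cl2, 0 °C
Reagents that add atoms: N-chlorosuccinimide, O=C1CCC(=O)N1Cl
Why: Appel-type chlorination of the electron-rich benzylic alcohol under neutral conditions.

Step 15
Reactants: 14 homopropargylic alcohol; 19 benzylic chloride
Product: 21 (2E,5R,6E,10E)-1-[2-(tert-butyldimethylsilyloxy)-5-methoxy-3-methylphenyl]-11-[(2S,4S)-4-(tert-butyldimethylsilyloxy)-5,5-dimethyloxolan-2-yl]-3,7-dimethyldodeca-2,6,10-trien-5-ol, via alkenylalane 20 (not isolated)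
Conditions: Me3Al (3 equiv), Cp2ZrCl2 (0.25 equiv), CH2Cl2, 0 → 23 °C; then 19, Pd(PPh3)4 (5 mol %), THF, 23 °C
Reagents that add atoms: trimethylaluminium, C[Al](C)C
Why: Zr-catalysed syn-methylalumination of the terminal alkyne (Negishi carboalumination) places methyl on C3' and aluminium on C2' on the same side, so C2'=C3' is formed E, and Pd-catalysed cross-coupling of the alkenylalane with the benzylic chloride (Negishi coupling) should proceed with retention of the alkene geometry, the C5' hydroxyl being carried as its aluminium alkoxide.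

Step 16
Reactants: 21 C5' alcohol
Product: 22 (2E,5R,6E,10E)-1-[2-(tert-butyldimethylsilyloxy)-5-methoxy-3-methylphenyl]-11-[(2S,4S)-4-(tert-butyldimethylsilyloxy)-5,5-dimethyloxolan-2-yl]-3,7-dimethyldodeca-2,6,10-trien-5-yl acetate
Conditions: Ac2O, pyridine, DMAP (cat.), CH2Cl2, 0 → 23 °C
Reagents that add atoms: acetic anhydride, CC(=O)OC(C)=O
Why: DMAP-catalysed acetylation of the only free hydroxyl (O5'), without change at C5'.

Step 17
Reactants: 22 bis-silyl acetate
Product: 23 (2E,5R,6E,10E)-1-(2-hydroxy-5-methoxy-3-methylphenyl)-11-[(2S,4S)-4-hydroxy-5,5-dimethyloxolan-2-yl]-3,7-dimethyldodeca-2,6,10-trien-5-yl acetate (CNP0148147.2)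
Conditions: HF·pyridine, pyridine, THF, 0 → 23 °C
Reagents that add atoms: none
Why: Fluoride cleavage of the aryl and the secondary silyl ethers under buffered conditions that should leave the allylic acetate and the allylic oxolane ether in place.

**Compound list**

1 | 3-methylbut-2-en-1-ol (prenol) | CC(C)=CCO | starting material
2 | [(2R)-3,3-dimethyloxiran-2-yl]methanol | OC[C@H]1OC1(C)C | intermediate
3 | geraniol | CC(C)=CCC/C(C)=C/CO | starting material
4 | geranyl 4-methoxybenzyl ether | CC(C)=CCC/C(C)=C/COCc1ccc(OC)cc1 | intermediate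
5 | (2E,6E)-8-[(4-methoxybenzyl)oxy]-2,6-dimethylocta-2,6-dien-1-ol | OC/C(C)=C/CC/C(C)=C/COCc1ccc(OC)cc1 | intermediate
6 | 1-({[(2E,6E)-8-bromo-3,7-dimethylocta-2,6-dien-1-yl]oxy}methyl)-4-methoxybenzene | BrC/C(C)=C/CC/C(C)=C/COCc1ccc(OC)cc1 | intermediate
7 | 1-methoxy-4-({[(2E,6E)-3,7-dimethyl-8-(phenylsulfonyl)octa-2,6-dien-1-yl]oxy}methyl)benzene | O=S(=O)(C/C(C)=C/CC/C(C)=C/COCc1ccc(OC)cc1)c1ccccc1 | intermediate
8 | sodium 2-[(2S)-oxiran-2-yl]propan-2-olate | [Na+].CC(C)([O-])[C@@H]1CO1 | intermediate (not isolated)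
9 | (3S,6E,10E)-12-[(4-methoxybenzyl)oxy]-2,6,10-trimethyl-5-(phenylsulfonyl)dodeca-6,10-diene-2,3-diol, both C5 epimers, present as sodium salts | CC(C)(O)[C@@H](O)CC(S(=O)(=O)c1ccccc1)/C(C)=C/CC/C(C)=C/COCc1ccc(OC)cc1 | intermediate (not isolated)
10 | (3S,5S)-5-[(2E,6E)-8-[(4-methoxybenzyl)oxy]-6-methylocta-2,6-dien-2-yl]-2,2-dimethyloxolan-3-ol | COc1ccc(COC/C=C(\C)CC/C=C(\C)[C@@H]2C[C@H](O)C(C)(C)O2)cc1 | intermediate
11 | tert-butyl{[(3S,5S)-5-[(2E,6E)-8-[(4-methoxybenzyl)oxy]-6-methylocta-2,6-dien-2-yl]-2,2-dimethyloxolan-3-yl]oxy}dimethylsilane | COc1ccc(COC/C=C(\C)CC/C=C(\C)[C@@H]2C[C@H](O[Si](C)(C)C(C)(C)C)C(C)(C)O2)cc1 | intermediate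
12 | (2E,6E)-7-[(2S,4S)-4-(tert-butyldimethylsilyloxy)-5,5-dimethyloxolan-2-yl]-3-methylocta-2,6-dien-1-ol | OC/C=C(\C)CC/C=C(\C)[C@@H]1C[C@H](O[Si](C)(C)C(C)(C)C)C(C)(C)O1 | intermediate
13 | (2E,6E)-7-[(2S,4S)-4-(tert-butyldimethylsilyloxy)-5,5-dimethyloxolan-2-yl]-3-methylocta-2,6-dienal | O=C/C=C(\C)CC/C=C(\C)[C@@H]1C[C@H](O[Si](C)(C)C(C)(C)C)C(C)(C)O1 | intermediate
14 | (4R,5E,9E)-10-[(2S,4S)-4-(tert-butyldimethylsilyloxy)-5,5-dimethyloxolan-2-yl]-6-methylundeca-5,9-dien-1-yn-4-ol | C#CC[C@@H](O)/C=C(\C)CC/C=C(\C)[C@@H]1C[C@H](O[Si](C)(C)C(C)(C)C)C(C)(C)O1 | intermediate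
15 | 4-methoxy-2-methylphenol | COc1ccc(O)c(C)c1 | starting material
16 | 2-hydroxy-5-methoxy-3-methylbenzaldehyde | COc1cc(C)c(O)c(C=O)c1 | intermediate
17 | 2-(tert-butyldimethylsilyloxy)-5-methoxy-3-methylbenzaldehyde | COc1cc(C)c(O[Si](C)(C)C(C)(C)C)c(C=O)c1 | intermediate
18 | [2-(tert-butyldimethylsilyloxy)-5-methoxy-3-methylphenyl]methanol | COc1cc(C)c(O[Si](C)(C)C(C)(C)C)c(CO)c1 | intermediate
19 | tert-butyl[2-(chloromethyl)-4-methoxy-6-methylphenoxy]dimethylsilane | COc1cc(C)c(O[Si](C)(C)C(C)(C)C)c(CCl)c1 | intermediate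
20 | (E)-alkenyl(dimethyl)alane from 14, O5' as dimethylaluminium alkoxide | C[Al](C)/C=C(\C)C[C@@H](O[Al](C)C)/C=C(\C)CC/C=C(\C)[C@@H]1C[C@H](O[Si](C)(C)C(C)(C)C)C(C)(C)O1 | intermediate (not isolated)
21 | (2E,5R,6E,10E)-1-[2-(tert-butyldimethylsilyloxy)-5-methoxy-3-methylphenyl]-11-[(2S,4S)-4-(tert-butyldimethylsilyloxy)-5,5-dimethyloxolan-2-yl]-3,7-dimethyldodeca-2,6,10-trien-5-ol | COc1cc(C)c(O[Si](C)(C)C(C)(C)C)c(C/C=C(\C)C[C@@H](O)/C=C(\C)CC/C=C(\C)[C@@H]2C[C@H](O[Si](C)(C)C(C)(C)C)C(C)(C)O2)c1 | intermediate
22 | acetate of 21 at O5' | COc1cc(C)c(O[Si](C)(C)C(C)(C)C)c(C/C=C(\C)C[C@@H](OC(C)=O)/C=C(\C)CC/C=C(\C)[C@@H]2C[C@H](O[Si](C)(C)C(C)(C)C)C(C)(C)O2)c1 | intermediate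
23 | (2E,5R,6E,10E)-1-(2-hydroxy-5-methoxy-3-methylphenyl)-11-[(2S,4S)-4-hydroxy-5,5-dimethyloxolan-2-yl]-3,7-dimethyldodeca-2,6,10-trien-5-yl acetate | COc1cc(C)c(O)c(C/C=C(\C)C[C@H](/C=C(\C)CC/C=C(\C)[C@@H]2C[C@H](O)C(C)(C)O2)OC(C)=O)c1 | target

**Totals and risks**

Total step count: 17. Longest linear sequence: 12 steps (geraniol 3 to 23 through steps 2–10 and 15–17).

Steps most likely to fail:

1. Step 6 (Proposed new method). The Payne relay may not run in the aprotic medium (the carbanion fails to open the transposed oxirane or attacks another carbon), the Pd stage may give C-allylation or oligomers instead of ether closure, or the ring closure may show poor facial selectivity at C12'. Fallback with known chemistry, setting out from 5 and coming back at 10: MnO2 oxidation of 5 should give the dienal F1; Brown allylation with (−)-B-allyldiisopinocampheylborane should set C12' as S and give the homoallylic alcohol F2; olefin cross-metathesis with 2-methyl-2-butene (second-generation Ru benzylidene catalyst) should turn the vinyl group into the prenyl group of the trienol F3; Shi epoxidation with the ketone of the L-fructose series should epoxidise the only trisubstituted alkene without an allylic oxygen and give the 14'S epoxy alcohol F4; camphorsulfonic acid in CH2Cl2 should then close the oxolane by 5-endo opening of the oxirane at its tertiary carbon and give 10.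

2. Step 15. Chelation by the C5' aluminium alkoxide may drive syn-to-anti isomerisation of the alkenylalane (loss of E geometry), the Lewis-acidic medium may open the allylic oxolane ether, or transmetalation to Pd may be slow. Fallback setting out from 14 and coming back at 21: silylation (Et3SiCl, imidazole) should give the triethylsilyl ether F5; Zr-catalysed methylalumination followed by iodinolysis should give the (E)-alkenyl iodide F6; zinc insertion into 19 (Zn, LiCl, THF) should give the benzylic zinc chloride F7; Pd-catalysed Negishi coupling of F6 with F7 should give the coupled silyl ether F8; PPTS in MeOH should remove the triethylsilyl group selectively and give 21.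

3. Step 10. The β,β-disubstituted enal may react with low facial selectivity, or allenyl and propargyl transfer may compete. Fallback setting out from 12 and coming back at 14: iridium-catalysed transfer-hydrogenative carbonyl propargylation of the allylic alcohol 12 with 3-chloro-1-(trimethylsilyl)propyne (cyclometallated Ir–bisphosphine catalyst, enantiomer chosen for 5'R) should give the silylated homopropargylic alcohol F9 directly from the alcohol oxidation level; K2CO3 in MeOH should remove the C-silyl group and give 14.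

Further compounds
F1 | step 6 | (2E,6E)-8-[(4-methoxybenzyl)oxy]-2,6-dimethylocta-2,6-dienal | O=C/C(C)=C/CC/C(C)=C/COCc1ccc(OC)cc1
F2 | step 6 | (4S,5E,9E)-11-[(4-methoxybenzyl)oxy]-5,9-dimethylundeca-1,5,9-trien-4-ol | C=CC[C@H](O)/C(C)=C/CC/C(C)=C/COCc1ccc(OC)cc1
F3 | step 6 | (5S,6E,10E)-12-[(4-methoxybenzyl)oxy]-2,6,10-trimethyldodeca-2,6,10-trien-5-ol | CC(C)=CC[C@H](O)/C(C)=C/CC/C(C)=C/COCc1ccc(OC)cc1
F4 | step 6 | (2S,3E,7E)-1-[(2S)-3,3-dimethyloxiran-2-yl]-9-[(4-methoxybenzyl)oxy]-3,7-dimethylnona-3,7-dien-2-ol | CC1(C)O[C@H]1C[C@H](O)/C(C)=C/CC/C(C)=C/COCc1ccc(OC)cc1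
F5 | step 15 | triethylsilyl ether of 14 at O5' | C#CC[C@@H](O[Si](CC)(CC)CC)/C=C(\C)CC/C=C(\C)[C@@H]1C[C@H](O[Si](C)(C)C(C)(C)C)C(C)(C)O1
F6 | step 15 | (E)-alkenyl iodide from F5 (iodine on C2', methyl on C3') | I/C=C(\C)C[C@@H](O[Si](CC)(CC)CC)/C=C(\C)CC/C=C(\C)[C@@H]1C[C@H](O[Si](C)(C)C(C)(C)C)C(C)(C)O1
F7 | step 15 | [2-(tert-butyldimethylsilyloxy)-5-methoxy-3-methylbenzyl]zinc chloride | COc1cc(C)c(O[Si](C)(C)C(C)(C)C)c(C[Zn]Cl)c1
F8 | step 15 | triethylsilyl ether of 21 at O5' | COc1cc(C)c(O[Si](C)(C)C(C)(C)C)c(C/C=C(\C)C[C@@H](O[Si](CC)(CC)CC)/C=C(\C)CC/C=C(\C)[C@@H]2C[C@H](O[Si](C)(C)C(C)(C)C)C(C)(C)O2)c1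
F9 | step 10 | 1-(trimethylsilyl) derivative of alkyne 14 | C[Si](C)(C)C#CC[C@@H](O)/C=C(\C)CC/C=C(\C)[C@@H]1C[C@H](O[Si](C)(C)C(C)(C)C)C(C)(C)O1
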